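**Small charge.** A small charge of starting material, 0.050 M, meets both nucleophiles in excess, at 2.50 equiv and 1.50 equiv, which makes it the limiting reagent.

| flask | starting material | first nucleophile | second nucleophile | temperature | remark | time |
|---|---|---|---|---|---|---|
| teal | 0.050 M | 2.5 equiv | 1.5 equiv | 110 °C | the very flask that is asked about, followed so far |  |
| red | 0.025 M | 2.5 equiv | 1.5 equiv | 105 °C | run made earlier |  |
| flask | 0.050 M | 2.50 equiv | 1.50 equiv | 110 °C |  | 6.0 h |

- teal (time / h: target / %, starting material / %): 0.833: 66.3, 0.7; 1.50: 66.9, 0; 2.50: 67.4, 0.2; 3.00: 67.0, 0; 4.00: 67.7, 0.2; 5.00: 67.4, 0; 6.00: 66.2, 0
- red (time / h: target / %, starting material / %): 0.167: 16.7, 55.0; 0.500: 48.6, 16.4; 0.833: 61.8, 5.0; 1.33: 67.4, 0.9; 2.00: 67.7, 0.4; 2.50: 67.6, 0; 3.00: 66.7, 0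

(scatter of a reading: 0.5 percentage points)

- zeta: at 6.0 h raise the temperature by 20 K, then wait 12 h
- delta: change nothing and wait 12 h more
- theta: at 6.0 h take out 90% of the target then present, then wait 12 h
- gamma: at 6.0 h add first nucleophile, 100% of the amount charged, then wait 12 h

* target, in percent of the starting material first charged, at 6.0 h
* what to do for the largest gain in target; "none" if nothing gains more than 2 percentage points (zeta / delta / theta / gamma / none)
* target present, with what was taken out counted in, in percent of the starting material first charged, after theta
* target present, with what was taken out counted in, in percent of the starting material first charged, after gamma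

- removed target is counted in
- additions bring no volume worth counting

**Read the plateau.** Average the teal target readings from 1.50 h on: they give 0.671 of the charge, with starting material reading 0% at 6.00 h. The red run, at half the concentration, reads 67.7% at 2.00 h. So in the teal run a fraction 0.329 does not read as target.

**Suspect an intermediate.** Look at the red run at 0.167 h: of the 45 percentage points that has reacted, just 0.371 stands as target, less than the teal plateau fraction. Suppose, then, a short-lived intermediate that each nucleophile captures, one molecule per capture.

**Compare two rates.** Take one moment. Both captures act on the same intermediate, so its amount cancels from their ratio, and each rate constant times its nucleophile remains. Both nucleophiles scale with the charge, so concentration cancels too. Now divide target over loss by the charged ratio of first to second nucleophile: this reads 1.22. Call it the capture ratio per equivalent, a selectivity factor.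

**Let it drift.** Captures spend nucleophile. On the teal readings, and if each capture spends one nucleophile, the first loses 26.8% of its charge and the second 21.9%, so their ratio ends at 0.937 of its starting value.

**Commit.** With starting material reading 0%, expect target to stay at 0.671 of the charge at 6.0 h. Take both captures as one-way, since the teal target readings stay level from 1.50 h to 6.00 h: waiting, heating, removal and added first nucleophile then meet starting material reading 0%, so choose none, with theta and gamma both at that same figure.

**The forecast.** It gives 67%, none, 67% after theta and 67% after gamma, reasoning that “about a third goes irreversibly elsewhere”. My reckoning makes the same choice, and its figure rounds to the forecast's.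

**The result.** The flask gives 66.9%, best choice none, 66.9% after theta and 66.9% after gamma.

    second nucleophile + intermediate → other capture product (k = 120 M⁻¹ h⁻¹, Ea = 81.0 kJ mol⁻¹)
    starting material → intermediate (k = 5.90 h⁻¹, Ea = 120 kJ mol⁻¹)
    first nucleophile + intermediate → target (k = 150 M⁻¹ h⁻¹, Ea = 72.0 kJ mol⁻¹)
    (constants at 110 °C)

**Two captures.** At the start of this flask, first nucleophile takes intermediate 2.08 times as fast as second nucleophile. At 0.600 h in this flask, with 74.3% of the first nucleophile and 78.8% of the second nucleophile left, each of its own charge, the factor is 1.96.

**Second flask.** Charge a neighbour flask with 10.0 equiv of first nucleophile, all else as in the recipe: 1.22 gives target over loss of 8.16, a fraction 0.891. The computed neighbour holds 89.2% target and 10.8% other capture product.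

The numbers in the tables are calculated from invented constants, noise included.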